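Each coupling partner that becomes target takes one substrate with it, so c(target) plus c(partner) stays at the partner charge for as long as nothing else takes partner. In the cedar run partner is the limiting reagent, 32.0 mM against 240 mM of substrate, which puts the ceiling at 13.3% of the substrate charged.

| setting | larch | alder | ash | maple | cedar |
|---|---|---|---|---|---|
| substrate | 80.0 mM | 40.0 mM | 160 mM | 80.0 mM | 240 mM |
| coupling partner | 96.0 mM | 56.0 mM | 96.0 mM | 96.0 mM | 32.0 mM |
| free catalyst | 4.00 mM | 4.00 mM | 4.00 mM | 2.00 mM | 4.00 mM |
| time |  |  |  |  | 5.9 h |

| larch run: time / h | larch run: [target] / mM | alder run: time / h | alder run: [target] / mM | ash run: time / h | ash run: [target] / mM | maple run: time / h | maple run: [target] / mM |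
|---|---|---|---|---|---|---|---|
| 0.24 | 11.1 | 0.24 | 3.7 | 0.24 | 20.9 | 0.24 | 8.1 |
| 0.53 | 18.6 | 0.53 | 5.3 | 0.53 | 32.9 | 0.53 | 12.5 |
| 1.2 | 28.8 | 1.2 | 12.0 | 1.2 | 48.7 | 1.2 | 22.1 |
| 2.6 | 35.5 | 2.6 | 15.3 | 2.6 | 58.2 | 2.6 | 29.1 |
| 5.9 | 40.1 | 5.9 | 20.4 | 5.9 | 60.3 | 5.9 | 33.5 |

(each reading ± 0.6 mM)

1. the exponent of [coupling partner] in the starting rate at the charge of the larch run (at the point where two percent of the substrate have become target)
2. the exponent of [substrate] in the starting rate at the charge of the larch run (at the point where two percent of the substrate have become target) (one fixed amount of target, the same in the runs compared)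
3. target in the cedar run at 5.9 h, as a share of the substrate charged

- Overall: substrate + coupling partner -> target, with free catalyst as catalyst.
- Constant volume, constant temperature.
- An order is taken over about fifteen percent of the charge, up and down.

Start with the main way. From larch to ash you double the substrate, and the first reading goes from 11.1 mM to 20.9 mM, an order of 0.913. Alder against larch then gives about 0.752 in partner, a shaky figure since that alder reading is 3.7 mM with a scatter of 0.6 mM. I take both orders as about one.

Now the stall. The larch run reaches 40.1 mM from 96.0 mM of partner, and I assume partner is what it is running short of. Suppose a rival way takes partner in proportion to c(partner) squared, while the main way goes with c(substrate) times c(partner). Add that race up as partner falls to nothing, with substrate held at its mean: the target made is mean c(substrate) over Q, times the natural log of one plus Q times the partner charge over mean c(substrate). With a mean substrate of 0.0600 M, a trial Q of 2.3 put inside the log returns 2.31 from the last larch reading. This Q is the loss ratio, the c(substrate) per c(partner) at which both ways take partner equally.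

In the cedar run the mean substrate is 0.224 M, so the share of partner reaching target is 86.4%, and the target comes to 11.5% of the substrate charged.

The weak link is the rival's dependence on partner. If its pace per partner did not change with the charge, the share would be mean c(substrate) over that mean plus a fixed term, which larch reads as 0.0836 M, and cedar would drop to 9.69%. For alder the fixed term gives 14.7 mM and Q gives 21.6 mM, against a reading of 20.4 mM. For ash they give 58.4 mM and 56.0 mM, against 60.3 mM. Ash leans to the fixed term, but the fixed term misses alder by more than Q misses ash, and the alder partner charge of 56.0 mM stands nearer the cedar charge than the ash one does. So I keep Q, and my number stands.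

The forecast gives 0.9 for partner, 0.95 for substrate and 12.2% for cedar, with the words: “If death slows at low partner, consumption is nearly complete.”

The cedar run gives 12.0%, with orders of 1.0 in partner and 1.0 in substrate.

    2 free catalyst ⇌ catalyst dimer, settled at all times (760.0 M⁻¹)
    free catalyst + substrate + coupling partner → target + free catalyst (5652 M⁻² h⁻¹)
    2 coupling partner → lost reagent (3.272 M⁻¹ h⁻¹)
    target + coupling partner → side product (2.815 M⁻¹ h⁻¹)

That result means 89.9% of the cedar partner became target. In the maple run, halving the catalyst took the starting rate from 54 mM h⁻¹ to 35 mM h⁻¹, and neither loss step in the equations carries catalyst. Scaling Q by that ratio gives 3.59 for maple. With a mean substrate of 0.0633 M, maple should reach 32.8 mM, and its last reading is 33.5 mM.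

All runs were computed with made-up constants, noise included.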